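**Plan**

Numbering used: 1,2-dioxane O1–O2–C3(Me, chain)–C4H2–C4a(Me)–C7a(H); lactone C4a–O5–C6(=O)–C7H2–C7a; chain carbons C1'–C16'.
Retrosynthesis cuts, in order: the C9'=C10' alkene (Horner–Wadsworth–Emmons); O2–C7a (retro-oxa-Michael to a butenolide hydroperoxide); O1–C3 (hydroperoxysilylation of a C3=C4 alkene); then C7–C7a and O5–C4a together, a retro-(3+2) of the lactone onto a diene.
Feature used: C7a–C4a(Me)–C4–C3(Me) is a 2,4-dimethylbuta-1,3-diene skeleton and O5–C6(=O)–C7 is an acetic acid unit bridging the vicinal pair C7a/C4a. A carboxymethyl radical can therefore add to the diene CH2 (C7a) and its own carboxylate can close on the allyl terminus C4a, leaving C3=C4 for the peroxide.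
Forward order: C11 alkynol → diene (carboalumination/coupling) → γ-lactone ring (step 3) → butenolide → C3 silyl peroxide → 1,2-dioxane ring (oxa-Michael) → triene last.
Stereochemistry: C4a from the chiral copper catalyst in step 3; C7a from C4a through the obligatory cis ring fusion in step 6; C3 arises without facial control in step 5 and the (3S)-epimer is taken by chromatography after ring closure; the E,E,E-triene comes from the commercial dienal (two alkenes) and the olefination (one).

Key step: step 3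

The enantiomer of the ligand that gives the (5R)-lactone is used in step 3.

**Route**

Step 1
Reactants: 1 undec-10-yn-1-ol
Product: 2 tert-butyl(diphenyl)(undec-10-yn-1-yloxy)silane
Conditions: TBDPSCl, imidazole, DCM, 0 °C to rt
Reagents that add atoms: tert-butyl(chloro)diphenylsilane, CC(C)(C)[Si](Cl)(c1ccccc1)c1ccccc1
Why: Standard silylation of a primary alcohol gives an ether that should survive the organoaluminium, radical, enolate and peroxide chemistry and is removed with fluoride near the end.

Step 2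
Reactants: 2 tert-butyl(diphenyl)(undec-10-yn-1-yloxy)silane; 3 2-bromoprop-1-ene
Product: 5 tert-butyl{[(10E)-10,12-dimethyltrideca-10,12-dien-1-yl]oxy}diphenylsilane, via alkenyl(dimethyl)alane 4 (not isolated)
Conditions: Me3Al, Cp2ZrCl2 (25 mol %), DCM, 0 °C to rt; then 3, ZnCl2, Pd(PPh3)4 (5 mol %), THF, rt
Reagents that add atoms: trimethylaluminium, C[Al](C)C
Why: Zirconium-catalysed Negishi carboalumination adds Me and Al syn across the terminal alkyne (Me to the internal carbon), which fixes the (E)-trisubstituted alkene, and the alkenylalane is cross-coupled in the same flask with 3 (Negishi coupling) with retention of geometry.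

Step 3
Reactants: 5 tert-butyl{[(10E)-10,12-dimethyltrideca-10,12-dien-1-yl]oxy}diphenylsilane; 6 bromoacetic acid
Product: 7 (5R)-5-[(1E)-11-{[tert-butyl(diphenyl)silyl]oxy}-2-methylundec-1-en-1-yl]-5-methyloxolan-2-one
Conditions: Cu(MeCN)4PF6 (10 mol %), t-Bu-BOX [2,2'-(propane-2,2-diyl)bis(4-tert-butyl-4,5-dihydrooxazole), 12 mol %, antipode giving (5R)-7], Cs2CO3 (0.6 equiv), EtOAc, blue LEDs (450 nm), rt
Reagents that add atoms: none
Why: Proposed new method: the monovalent copper bis(oxazoline) carboxylate formed from 6 is excited by blue light and loses bromine from its own bromoacetate ligand, the carboxymethyl radical adds to the unsubstituted CH2 terminus of diene 5 (the future C7a, making C7–C7a), and the resulting doubly tertiary allyl radical (C4a–C4–C3) is captured at the divalent copper carboxylate to an allyl trivalent copper species that forms O5–C4a by reductive elimination and returns monovalent copper. The closest known reaction types are the copper/bis(oxazoline)-catalysed enantioselective three-component carbo-esterification of 1,3-dienes with alkyl radical precursors and carboxylic acids, the Kharasch–Sosnovsky allylic oxidation and, for the racemic bond construction itself, the Mn(OAc)3 lactone annulation of conjugated dienes with acetic acid; what is new is that radical and carboxylate sit in one reagent, so that a two-component (3+2) annulation results, and that the C–O bond is made at a fully substituted carbon. The γ-lactone ring closes by 5-exo attack of the carboxylate oxygen on the C4a terminus of the allyl unit, the alternative 7-endo closure at C3 being disfavoured by ring size. The only new stereocentre, C4a [(5R) in 7], is set in this C–O bond-forming step by the C2-symmetric ligand on copper, which has to tell the methyl group from the alkenyl group at a copper-bound allyl terminus. The step needs regioselective radical addition, secured by the sterically open CH2 terminus and the stability of the doubly tertiary allyl radical, and chemoselectivity for the diene over the product, secured because the isolated trisubstituted alkene of 7 is a poor radical acceptor; loss of alkene geometry would be harmless because C3 becomes sp3 in step 5.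

Step 4
Reactants: 7 (5R)-5-[(1E)-11-{[tert-butyl(diphenyl)silyl]oxy}-2-methylundec-1-en-1-yl]-5-methyloxolan-2-one
Product: 10 (5R)-5-[(1E)-11-{[tert-butyl(diphenyl)silyl]oxy}-2-methylundec-1-en-1-yl]-5-methylfuran-2(5H)-one, via 3-(phenylselanyl) lactone 8 (not isolated), via 3-(benzeneseleninyl) lactone 9 (not isolated)
Conditions: LiN(iPr)2, THF, −78 °C; PhSeBr, −78 °C; then NaIO4, NaHCO3, THF/MeOH/H2O, 0 °C to rt
Reagents that add atoms: none
Why: α-Selenenylation of the lactone lithium enolate followed by selenoxide syn-elimination is the standard lactone-to-butenolide dehydrogenation; periodate is chosen so that the trisubstituted alkene is not epoxidised, and C4a, which has no α-hydrogen, is untouched.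

Step 5
Reactants: 10 (5R)-5-[(1E)-11-{[tert-butyl(diphenyl)silyl]oxy}-2-methylundec-1-en-1-yl]-5-methylfuran-2(5H)-one
Product: 11 (5S)-5-[(2S)-11-{[tert-butyl(diphenyl)silyl]oxy}-2-methyl-2-[(triethylsilyl)peroxy]undecyl]-5-methylfuran-2(5H)-one, expected together with its (2R)-epimer and carried on as the mixture
Conditions: Co(thd)2 (thd = 2,2,6,6-tetramethylheptane-3,5-dionate, 10 mol %), O2 (1 atm), Et3SiH, 1,2-dichloroethane, rt
Reagents that add atoms: dioxygen, O=O; triethylsilane, CC[SiH](CC)CC
Why: In the Mukaiyama–Isayama hydroperoxysilylation a cobalt hydride transfers a hydrogen atom to C4 of the electron-rich trisubstituted alkene, the tertiary C3 radical traps O2 and the peroxyl is silylated while the electron-poor butenolide alkene is left alone; the C3 radical is planar and remote from C4a, so no useful facial bias is expected and C3 is secured by separation in step 6.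

Step 6
Reactants: 11 (5S)-5-[(2S)-11-{[tert-butyl(diphenyl)silyl]oxy}-2-methyl-2-[(triethylsilyl)peroxy]undecyl]-5-methylfuran-2(5H)-one (with its epimer)
Product: 13 (3S,4aS,7aS)-3-(9-{[tert-butyl(diphenyl)silyl]oxy}nonyl)-3,4a-dimethyltetrahydro-3H-furo[3,2-c][1,2]dioxin-6(4H)-one, via free hydroperoxide 12 (not isolated)
Conditions: HCl (cat.), MeOH, 0 °C; then Et2NH, CF3CH2OH, rt; chromatography on silica gel to remove the (3R)-epimer
Reagents that add atoms: none
Why: Acid methanolysis frees the hydroperoxide and amine-promoted intramolecular oxa-Michael addition (6-exo-trig) closes the 1,2-dioxane; the tether can reach C7a only from the butenolide face that carries C4, so the ring fusion is cis and C7a follows from C4a, and the C3 epimers, now diastereomeric bicycles, should be separable.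

Step 7
Reactants: 13 (3S,4aS,7aS)-3-(9-{[tert-butyl(diphenyl)silyl]oxy}nonyl)-3,4a-dimethyltetrahydro-3H-furo[3,2-c][1,2]dioxin-6(4H)-one
Product: 14 (3S,4aS,7aS)-3-(9-hydroxynonyl)-3,4a-dimethyltetrahydro-3H-furo[3,2-c][1,2]dioxin-6(4H)-one
Conditions: HF·pyridine, pyridine, THF, 0 °C to rt
Reagents that add atoms: none
Why: Fluoride cleavage of the silyl ether under mildly acidic, non-reducing conditions should leave the dialkyl peroxide and the base-sensitive β-peroxy lactone intact.

Step 8
Reactants: 14 (3S,4aS,7aS)-3-(9-hydroxynonyl)-3,4a-dimethyltetrahydro-3H-furo[3,2-c][1,2]dioxin-6(4H)-one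
Product: 15 9-[(3S,4aS,7aS)-3,4a-dimethyl-6-oxohexahydro-3H-furo[3,2-c][1,2]dioxin-3-yl]nonanal
Conditions: Dess–Martin periodinane, NaHCO3, DCM, 0 °C to rt
Reagents that add atoms: none
Why: Buffered Dess–Martin oxidation converts the primary alcohol to the aldehyde under neutral conditions that do not touch the O–O bond or the stereocentres.

Step 9
Reactants: 16 (2E,4E)-hepta-2,4-dienal
Product: 17 (2E,4E)-hepta-2,4-dien-1-ol
Conditions: NaBH4, CeCl3·7H2O, MeOH, 0 °C
Reagents that add atoms: none
Why: Luche reduction gives clean 1,2-reduction of the dienal without conjugate reduction or loss of the E,E geometry.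

Step 10
Reactants: 17 (2E,4E)-hepta-2,4-dien-1-ol
Product: 18 (2E,4E)-1-bromohepta-2,4-diene
Conditions: PBr3, pyridine (cat.), Et2O, −10 °C; used crude
Reagents that add atoms: phosphorus tribromide, BrP(Br)Br
Why: Bromination of the primary dienyl alcohol with PBr3 at low temperature should give the conjugated primary bromide, which is the thermodynamically preferred allylic isomer.

Step 11
Reactants: 18 (2E,4E)-1-bromohepta-2,4-diene
Product: 19 diethyl [(2E,4E)-hepta-2,4-dien-1-yl]phosphonate
Conditions: P(OEt)3, neat, 100 °C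
Reagents that add atoms: triethyl phosphite, CCOP(OCC)OCC
Why: The Michaelis–Arbuzov reaction of a primary allylic bromide delivers the linear conjugated dienylphosphonate with loss of bromoethane.

Step 12
Reactants: 15 9-[(3S,4aS,7aS)-3,4a-dimethyl-6-oxohexahydro-3H-furo[3,2-c][1,2]dioxin-3-yl]nonanal; 19 diethyl [(2E,4E)-hepta-2,4-dien-1-yl]phosphonate
Product: 20 (3S,4aS,7aS)-3-[(9E,11E,13E)-hexadeca-9,11,13-trien-1-yl]-3,4a-dimethyltetrahydro-3H-furo[3,2-c][1,2]dioxin-6(4H)-one (CNP0229098.1)
Conditions: 19, LiN(SiMe3)2 (slightly less than 1 equiv relative to 19), THF, −78 °C; then 15, −78 to 0 °C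
Reagents that add atoms: none
Why: In this Horner–Wadsworth–Emmons olefination the preformed lithiated dienylphosphonate (no free amide base) adds through its α-carbon to the aldehyde at low temperature and should eliminate mainly to the (E)-alkene, completing the E,E,E-triene without touching the three ring stereocentres.

**Compound list**

1 | undec-10-yn-1-ol | OCCCCCCCCCC#C | starting material
2 | tert-butyl(diphenyl)(undec-10-yn-1-yloxy)silane | CC(C)(C)[Si](OCCCCCCCCCC#C)(c1ccccc1)c1ccccc1 | intermediate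
3 | 2-bromoprop-1-ene | CC(Br)=C | starting material
4 | [(1E)-11-{[tert-butyl(diphenyl)silyl]oxy}-2-methylundec-1-en-1-yl](dimethyl)alumane | C[Al](C)/C=C(\C)CCCCCCCCCO[Si](c1ccccc1)(c1ccccc1)C(C)(C)C | intermediate
5 | tert-butyl{[(10E)-10,12-dimethyltrideca-10,12-dien-1-yl]oxy}diphenylsilane | C=C(C)/C=C(\C)CCCCCCCCCO[Si](c1ccccc1)(c1ccccc1)C(C)(C)C | intermediate
6 | bromoacetic acid | OC(=O)CBr | starting material
7 | (5R)-5-[(1E)-11-{[tert-butyl(diphenyl)silyl]oxy}-2-methylundec-1-en-1-yl]-5-methyloxolan-2-one | CC(C)(C)[Si](c1ccccc1)(c2ccccc2)OCCCCCCCCC/C(C)=C/[C@]3(C)OC(=O)CC3 | intermediate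
8 | (5R)-5-[(1E)-11-{[tert-butyl(diphenyl)silyl]oxy}-2-methylundec-1-en-1-yl]-5-methyl-3-(phenylselanyl)oxolan-2-one (both C3 epimers) | CC(C)(C)[Si](c1ccccc1)(c2ccccc2)OCCCCCCCCC/C(C)=C/[C@]3(C)OC(=O)C([Se]c4ccccc4)C3 | intermediate
9 | (5R)-3-(benzeneseleninyl)-5-[(1E)-11-{[tert-butyl(diphenyl)silyl]oxy}-2-methylundec-1-en-1-yl]-5-methyloxolan-2-one | CC(C)(C)[Si](c1ccccc1)(c2ccccc2)OCCCCCCCCC/C(C)=C/[C@]3(C)OC(=O)C([Se](=O)c4ccccc4)C3 | intermediate
10 | (5R)-5-[(1E)-11-{[tert-butyl(diphenyl)silyl]oxy}-2-methylundec-1-en-1-yl]-5-methylfuran-2(5H)-one | CC(C)(C)[Si](c1ccccc1)(c2ccccc2)OCCCCCCCCC/C(C)=C/[C@]3(C)OC(=O)C=C3 | intermediate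
11 | (5S)-5-[(2S)-11-{[tert-butyl(diphenyl)silyl]oxy}-2-methyl-2-[(triethylsilyl)peroxy]undecyl]-5-methylfuran-2(5H)-one | CC(C)(C)[Si](c1ccccc1)(c2ccccc2)OCCCCCCCCC[C@](C)(OO[Si](CC)(CC)CC)C[C@]3(C)OC(=O)C=C3 | intermediate
12 | (5S)-5-[(2S)-11-{[tert-butyl(diphenyl)silyl]oxy}-2-hydroperoxy-2-methylundecyl]-5-methylfuran-2(5H)-one | CC(C)(C)[Si](c1ccccc1)(c2ccccc2)OCCCCCCCCC[C@](C)(OO)C[C@]3(C)OC(=O)C=C3 | intermediate
13 | (3S,4aS,7aS)-3-(9-{[tert-butyl(diphenyl)silyl]oxy}nonyl)-3,4a-dimethyltetrahydro-3H-furo[3,2-c][1,2]dioxin-6(4H)-one | CC(C)(C)[Si](c1ccccc1)(c2ccccc2)OCCCCCCCCC[C@@]3(C)C[C@]4(C)OC(=O)C[C@@H]4OO3 | intermediate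
14 | (3S,4aS,7aS)-3-(9-hydroxynonyl)-3,4a-dimethyltetrahydro-3H-furo[3,2-c][1,2]dioxin-6(4H)-one | OCCCCCCCCC[C@@]1(C)C[C@]2(C)OC(=O)C[C@@H]2OO1 | intermediate
15 | 9-[(3S,4aS,7aS)-3,4a-dimethyl-6-oxohexahydro-3H-furo[3,2-c][1,2]dioxin-3-yl]nonanal | O=CCCCCCCCC[C@@]1(C)C[C@]2(C)OC(=O)C[C@@H]2OO1 | intermediate
16 | (2E,4E)-hepta-2,4-dienal | CC/C=C/C=C/C=O | starting material
17 | (2E,4E)-hepta-2,4-dien-1-ol | CC/C=C/C=C/CO | intermediate
18 | (2E,4E)-1-bromohepta-2,4-diene | CC/C=C/C=C/CBr | intermediate
19 | diethyl [(2E,4E)-hepta-2,4-dien-1-yl]phosphonate | CC/C=C/C=C/CP(=O)(OCC)OCC | intermediate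
20 | (3S,4aS,7aS)-3-[(9E,11E,13E)-hexadeca-9,11,13-trien-1-yl]-3,4a-dimethyltetrahydro-3H-furo[3,2-c][1,2]dioxin-6(4H)-one | CC/C=C/C=C/C=C/CCCCCCCC[C@@]1(C)C[C@]2(C)OC(=O)C[C@@H]2OO1 | target

**Step count and risks**

Total steps: 12. Longest linear sequence: 9 (steps 1–8 and 12).

Steps most likely to fail:

1. Step 3 (proposed new method). Enantioselection may be poor when the C–O bond forms at the hindered, fully substituted allyl terminus, the allyl intermediate may lose a proton to give a triene, or bromine abstraction may be sluggish. Fallback with known chemistry and a different bond construction (C4a–C4 instead of the lactone bonds): alkenylalane 4, generated from 2 as in step 2, is added to methyl 4-oxopentanoate under Ti(OiPr)4/BINOL catalysis (enantioselective addition of an alkenylaluminium reagent to a ketone, BINOL antipode chosen for the 4R carbinol). This should give, after work-up, methyl (4R,5E)-15-{[tert-butyl(diphenyl)silyl]oxy}-4-hydroxy-4,6-dimethylpentadec-5-enoate F1, which lactonises on gentle warming in toluene. The fallback sets out from 4 and returns to the route at 7.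

2. Step 5. Oxygen capture by the planar C3 radical has no facial discrimination, so half of the material ends in the wrong C3 series; hydrogen-atom transfer to the butenolide may also compete. Fallback with reagent control, setting out from 10:
 - Shi epoxidation (KHSO5, K2CO3, fructose-derived ketone of the antipode that gives the 2S,3R-epoxide, MeCN/dimethoxymethane/buffer, 0 °C) should give (5R)-5-[(2S,3R)-3-(9-{[tert-butyl(diphenyl)silyl]oxy}nonyl)-3-methyloxiran-2-yl]-5-methylfuran-2(5H)-one F2.
 - Perhydrolysis with ethereal H2O2 and catalytic H3PMo12O40 opens the epoxide at the tertiary carbon with inversion to (5R)-5-[(1R,2S)-11-{[tert-butyl(diphenyl)silyl]oxy}-2-hydroperoxy-1-hydroxy-2-methylundecyl]-5-methylfuran-2(5H)-one F3.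
 - Et2NH in CF3CH2OH closes the ring to (3S,4R,4aS,7aS)-3-(9-{[tert-butyl(diphenyl)silyl]oxy}nonyl)-4-hydroxy-3,4a-dimethyltetrahydro-3H-furo[3,2-c][1,2]dioxin-6(4H)-one F4.
 - 1,1'-Thiocarbonyldiimidazole converts the hindered C4 alcohol to O-[(3S,4R,4aS,7aS)-3-(9-{[tert-butyl(diphenyl)silyl]oxy}nonyl)-3,4a-dimethyl-6-oxohexahydro-3H-furo[3,2-c][1,2]dioxin-4-yl] 1H-imidazole-1-carbothioate F5; this acylation is the weak point of the fallback.
 - Barton–McCombie reduction (Bu3SnH, AIBN, toluene, 80 °C) removes the C4 oxygen; the ring geometry disfavours epoxide formation from the C4 radical.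
 The fallback returns to the route at 13.

3. Step 12. The phosphonate anion may deprotonate C7 and trigger retro-oxa-Michael opening of the peroxide ring, and the new alkene may form with incomplete E-selectivity. Fallback with reversed polarity, setting out from 14: Mitsunobu reaction with 1-phenyl-1H-tetrazole-5-thiol (PPh3 premixed with diisopropyl azodicarboxylate) gives 5-({9-[(3S,4aS,7aS)-3,4a-dimethyl-6-oxohexahydro-3H-furo[3,2-c][1,2]dioxin-3-yl]nonyl}sulfanyl)-1-phenyl-1H-tetrazole F6. Oxidation with H2O2 and catalytic (NH4)6Mo7O24 gives 5-({9-[(3S,4aS,7aS)-3,4a-dimethyl-6-oxohexahydro-3H-furo[3,2-c][1,2]dioxin-3-yl]nonyl}sulfonyl)-1-phenyl-1H-tetrazole F7. Julia–Kocienski olefination with commercial dienal 16 (KN(SiMe3)2 added to the mixture of F7 and 16, THF, −78 °C) then gives the triene directly. The fallback returns to the route at 20.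

**Further compounds**

F1 | step 3 | methyl (4R,5E)-15-{[tert-butyl(diphenyl)silyl]oxy}-4-hydroxy-4,6-dimethylpentadec-5-enoate | COC(=O)CC[C@@](C)(O)/C=C(\C)CCCCCCCCCO[Si](c1ccccc1)(c2ccccc2)C(C)(C)C
F2 | step 5 | (5R)-5-[(2S,3R)-3-(9-{[tert-butyl(diphenyl)silyl]oxy}nonyl)-3-methyloxiran-2-yl]-5-methylfuran-2(5H)-one | CC(C)(C)[Si](c1ccccc1)(c2ccccc2)OCCCCCCCCC[C@@]3(C)O[C@@H]3[C@]4(C)OC(=O)C=C4
F3 | step 5 | (5R)-5-[(1R,2S)-11-{[tert-butyl(diphenyl)silyl]oxy}-2-hydroperoxy-1-hydroxy-2-methylundecyl]-5-methylfuran-2(5H)-one | CC(C)(C)[Si](c1ccccc1)(c2ccccc2)OCCCCCCCCC[C@](C)(OO)[C@H](O)[C@]3(C)OC(=O)C=C3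
F4 | step 5 | (3S,4R,4aS,7aS)-3-(9-{[tert-butyl(diphenyl)silyl]oxy}nonyl)-4-hydroxy-3,4a-dimethyltetrahydro-3H-furo[3,2-c][1,2]dioxin-6(4H)-one | CC(C)(C)[Si](c1ccccc1)(c2ccccc2)OCCCCCCCCC[C@@]3(C)[C@H](O)[C@]4(C)OC(=O)C[C@@H]4OO3
F5 | step 5 | O-[(3S,4R,4aS,7aS)-3-(9-{[tert-butyl(diphenyl)silyl]oxy}nonyl)-3,4a-dimethyl-6-oxohexahydro-3H-furo[3,2-c][1,2]dioxin-4-yl] 1H-imidazole-1-carbothioate | CC(C)(C)[Si](c1ccccc1)(c2ccccc2)OCCCCCCCCC[C@@]3(C)[C@H](OC(=S)n5ccnc5)[C@]4(C)OC(=O)C[C@@H]4OO3
F6 | step 12 | 5-({9-[(3S,4aS,7aS)-3,4a-dimethyl-6-oxohexahydro-3H-furo[3,2-c][1,2]dioxin-3-yl]nonyl}sulfanyl)-1-phenyl-1H-tetrazole | c1ccccc1-n1nnnc1SCCCCCCCCC[C@@]2(C)C[C@]3(C)OC(=O)C[C@@H]3OO2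
F7 | step 12 | 5-({9-[(3S,4aS,7aS)-3,4a-dimethyl-6-oxohexahydro-3H-furo[3,2-c][1,2]dioxin-3-yl]nonyl}sulfonyl)-1-phenyl-1H-tetrazole | O=S(=O)(CCCCCCCCC[C@@]1(C)C[C@]2(C)OC(=O)C[C@@H]2OO1)c1nnnn1-c1ccccc1
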